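**Retrosynthetic overview**
1. One disconnection: the alkyl C–O bond of the ester, leading back to 3-(4-hydroxyphenyl)propanoic acid (1) and nonadec-1-ene (2), both catalogue chemicals.
2. Forward: 2 is hydroborated to the B-alkylborane 3, and its primary C–B bond is exchanged in the same flask for the C–O bond to the carboxylate of 1, giving the target ester 4.
3. No ring is formed; the benzene ring is bought with 1 and the phenol is carried unprotected.
4. No stereocentre is present or created.

Assumption: the target has no stereocentre, so "single enantiomer" is read as the one achiral compound drawn.

**Step 1**
Reactants: 1 3-(4-hydroxyphenyl)propanoic acid; 2 nonadec-1-ene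
Product: 4 nonadecyl 3-(4-hydroxyphenyl)propanoate, via B-nonadecyl-9-BBN 3 (not isolated)
Conditions: 9-BBN dimer (0.5 equiv), THF, 0 to 23 °C; then 1 (1.2 equiv), Co(salen) (5 mol%), N-fluoro-2,4,6-trimethylpyridinium triflate (1.3 equiv), 2,4,6-collidine (1.2 equiv), PhCF3, 0 to 23 °C, argon
Reagents that add atoms: none
Why: Proposed new method: a one-pot formal anti-Markovnikov hydroacyloxylation, in which 9-BBN hydroboration of 2 (known, boron on C1) is followed by a new cobalt-catalysed oxidative C(sp3)–O coupling of the B-alkyl group with the carboxylate of 1, reasoned as follows: the N–F salt oxidises Co(salen) to a fluoride of trivalent cobalt, B–F bond formation drives transfer of the primary alkyl group from boron to cobalt (the planar salen ligand leaves no cis site for β-hydride loss), one-electron oxidation gives an alkyl complex of tetravalent cobalt, and the carboxylate, the only O–H of 1 that collidine deprotonates, displaces cobalt at CH2 by SN2 to form the ester C–O bond and return divalent cobalt; the closest known reaction type is the Co(salen)/N-fluoropyridinium/hydrosilane radical-polar crossover hydroalkoxylation and hydroacyloxylation of alkenes, which ends in the same SN2 attack of an O-nucleophile on an alkyl complex of tetravalent cobalt but gives the Markovnikov isomer, together with the B-alkyl transfer of the Suzuki–Miyaura coupling; no stereocentre is formed.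

**Compound list**
1 | 3-(4-hydroxyphenyl)propanoic acid (phloretic acid) | OC(=O)CCc1ccc(O)cc1 | starting material
2 | nonadec-1-ene | C=CCCCCCCCCCCCCCCCCC | starting material
3 | 9-nonadecyl-9-borabicyclo[3.3.1]nonane (B-nonadecyl-9-BBN) | CCCCCCCCCCCCCCCCCCCB1C2CCCC1CCC2 | intermediate
4 | nonadecyl 3-(4-hydroxyphenyl)propanoate | CCCCCCCCCCCCCCCCCCCOC(=O)CCc1ccc(O)cc1 | target

**Totals**
Total step count: 1 (one flask, two stages). Longest linear sequence: 1.

**Steps most likely to fail**
The route has a single step, so the list holds one entry.

1. Step 1 (the proposed new method). The alkyl transfer from boron to cobalt is unproven. The C–B bond may instead be fluorinated by the N–F salt or protonolysed by the acid, and some O-alkylation of the phenol cannot be excluded. The fallback uses known chemistry and sets out from 3 in the same flask. Oxidation with NaOH and H2O2 in THF–H2O at 0 to 50 °C (hydroboration–oxidation) gives nonadecan-1-ol F1. F1 and 1 are then heated with TsOH·H2O (5 mol%) in toluene at reflux under a Dean–Stark trap (Fischer esterification, which leaves the phenol unacylated). This gives 4, where the fallback comes back to the route.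

**Further compounds**
F1 | step 1 | nonadecan-1-ol | CCCCCCCCCCCCCCCCCCCO
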